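**Retrosynthetic overview**
1. Target ⇒ MeOH + a symmetric 2-benzylcyclohexane-1,3-dione. The cut is the aryl C–OMe bond of ring A, the ring with OH, CH2 and OMe side by side. The two hydrogens ring A loses on aromatising go to the ring-B linker, which is therefore carried as an E-stilbene.
2. Benzyl dione ⇒ 5-(arylethyl)cyclohexane-1,3-dione + ring-B benzaldehyde. The bridge CH2 is the formyl carbon, attached at C2, the only carbon nucleophile of the dione (reductive Knoevenagel alkylation).
3. Dione ⇒ isorhapontigenin (partial hydrogenation of its resorcinol ring) ⇒ Heck of 4-vinylguaiacol + 5-bromoresorcinol. Aldehyde ⇒ Vilsmeier–Haack para to OH on the stilbene from Heck of 4-vinylguaiacol + 3-bromo-5-methoxyphenol.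
4. Ring order: all four benzene rings are bought. Ring B and the guaiacol rings C and D stay aromatic throughout. Ring A is dearomatised once (to the dione) and re-formed as the last event.

Assumption: the target SMILES has no stereocentre, stereogenic axis or C=C bond, so it is achiral and needs no enantioselective step. The E-alkenes and the racemic or epimerisable ring carbons of the intermediates are all erased in the last step.

**Step 1**
Reactants: 1 2-methoxy-4-vinylphenol (4-vinylguaiacol); 2 3-bromo-5-methoxyphenol
Product: 3 3-[(E)-2-(4-hydroxy-3-methoxyphenyl)ethenyl]-5-methoxyphenol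
Conditions: Pd(OAc)2 (2 mol %), P(o-tol)3 (6 mol %), Et3N (3 equiv), BHT (cat.), DMF, 100 °C
Reagents that add atoms: none
Why: Mizoroki–Heck reaction: zerovalent palladium inserts into the C–Br bond, syn-carbopalladation at the vinyl terminus and syn-β-hydride elimination give the E-stilbene, and P(o-tol)3/Et3N is the classical system that tolerates free bromophenols.

**Step 2**
Reactants: 3 3-[(E)-2-(4-hydroxy-3-methoxyphenyl)ethenyl]-5-methoxyphenol
Product: 5 4-hydroxy-2-[(E)-2-(4-hydroxy-3-methoxyphenyl)ethenyl]-6-methoxybenzaldehyde, via aryl iminium chloride 4 (not isolated)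
Conditions: POCl3 (3 equiv), DMF (6 equiv), MeCN, 0 to 25 °C; then 2 M NaOH; HCl to pH 5
Reagents that add atoms: N,N-dimethylformamide CN(C)C=O (formyl carbon); water O (carbonyl oxygen)
Why: Vilsmeier–Haack formylation: the weak chloroiminium electrophile attacks only the meta-dioxygenated ring B and, as with 3,5-dimethoxyphenol, prefers the position para to the free OH, while the guaiacol ring and the alkene are too weakly nucleophilic; the basic work-up hydrolyses 4 and any aryl formates.

**Step 3**
Reactants: 1 2-methoxy-4-vinylphenol; 6 5-bromobenzene-1,3-diol (5-bromoresorcinol)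
Product: 7 5-[(E)-2-(4-hydroxy-3-methoxyphenyl)ethenyl]benzene-1,3-diol (isorhapontigenin)
Conditions: Pd(OAc)2 (2 mol %), P(o-tol)3 (6 mol %), Et3N (3 equiv), BHT (cat.), DMF, 100 °C
Reagents that add atoms: none
Why: Mizoroki–Heck reaction as in step 1, giving the E-stilbene with all phenols left free.

**Step 4**
Reactants: 7 isorhapontigenin
Product: 9 5-[2-(4-hydroxy-3-methoxyphenyl)ethyl]cyclohexane-1,3-dione, via dihydroisorhapontigenin 8 (not isolated)
Conditions: H2 (5 bar), 5% Pd/C, NaOH (2.2 equiv), H2O–EtOH, 50 °C; then HCl to pH 3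
Reagents that add atoms: none
Why: Heterogeneous hydrogenation (the dihydroresorcinol process): the C=C is saturated first, then the resorcinol mono-anion reacts through its enone-like keto tautomer, takes up exactly one more H2 and is parked as the inert 1,3-dione enolate, whereas the guaiacolate ring has no such tautomer and stays aromatic; 9 is symmetric, so no stereocentre arises.

**Step 5**
Reactants: 5 4-hydroxy-2-[(E)-2-(4-hydroxy-3-methoxyphenyl)ethenyl]-6-methoxybenzaldehyde; 9 5-[2-(4-hydroxy-3-methoxyphenyl)ethyl]cyclohexane-1,3-dione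
Product: 11 2-{4-hydroxy-2-[(E)-2-(4-hydroxy-3-methoxyphenyl)ethenyl]-6-methoxybenzyl}-5-[2-(4-hydroxy-3-methoxyphenyl)ethyl]cyclohexane-1,3-dione, via Knoevenagel alkylidene dione 10 (not isolated)
Conditions: L-proline (20 mol %), Hantzsch ester (diethyl 2,6-dimethyl-1,4-dihydropyridine-3,5-dicarboxylate, 1.1 equiv), EtOH, 40 °C
Reagents that add atoms: none
Why: Organocatalytic three-component reductive alkylation (proline-catalysed Knoevenagel condensation, then Hantzsch ester conjugate transfer hydrogenation): C2 is the only carbon nucleophile of 9, the strongly electrophilic alkylidene 10 is reduced before it can add a second dione, and the unactivated stilbene is untouched; the C2/C5 relationship is irrelevant because 11 enolises and both carbons become sp2 in step 6.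

**Step 6**
Reactants: 11 2-{4-hydroxy-2-[(E)-2-(4-hydroxy-3-methoxyphenyl)ethenyl]-6-methoxybenzyl}-5-[2-(4-hydroxy-3-methoxyphenyl)ethyl]cyclohexane-1,3-dione
Product: 13 2-{4-hydroxy-2-[2-(4-hydroxy-3-methoxyphenyl)ethyl]-6-methoxybenzyl}-5-[2-(4-hydroxy-3-methoxyphenyl)ethyl]-3-methoxyphenol (target), via vinylogous methyl ester 12 (not isolated)
Conditions: TsOH·H2O (5 mol %), MeOH, 3 Å MS, 60 °C; NaOAc (10 mol %), evaporate; 10% Pd/C (10 mol % Pd), N,N-dimethylacetamide, Ar, sealed tube, 140 °C
Reagents that add atoms: methanol CO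
Why: Proposed new method: redox-neutral methoxy-aromatisation with an internal hydrogen acceptor; acid-catalysed addition–elimination of MeOH at the vinylogous acid of 11 forms the new C–O bond chemoselectively (phenols do not etherify under these conditions) and, because the dione is symmetric, gives a single constitutional isomer 12; after the acid is quenched, zerovalent palladium activates C6–H of 12 as a surface enolate, and β-hydride elimination of C5–H followed by enolisation aromatises ring A; the two surface hydrides are consumed by the stilbene C=C, the only good acceptor present and present in exactly one equivalent, so in a closed vessel 12 is simply isomerised to 13; dehydrogenation of an enone to a phenol alone is roughly thermoneutral, so the coupled alkene hydrogenation supplies the driving force, and no external oxidant ever meets the electron-rich phenols; the closest known reaction types are the Pd/C–ethylene transfer-dehydrogenative conversion of cyclohexanones and alcohols into aryl ethers, the iodine–methanol aromatisation of cyclohexane-1,3-diones and the isoaromatisation of alkylidenecyclohexenones, none of which has been shown on a 1,3-dione-derived vinylogous ester with the substrate's own remote alkene as sole acceptor; no stereocentre is created and C5 of 12 is erased.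

**Compound list**
1 | 2-methoxy-4-vinylphenol (4-vinylguaiacol) | COc1cc(C=C)ccc1O | starting material
2 | 3-bromo-5-methoxyphenol | COc1cc(O)cc(Br)c1 | starting material
3 | 3-[(E)-2-(4-hydroxy-3-methoxyphenyl)ethenyl]-5-methoxyphenol | COc1cc(O)cc(/C=C/c2ccc(O)c(OC)c2)c1 | intermediate
4 | N-{4-hydroxy-2-[(E)-2-(4-hydroxy-3-methoxyphenyl)ethenyl]-6-methoxybenzylidene}-N-methylmethanaminium chloride | C[N+](C)=Cc1c(OC)cc(O)cc1/C=C/c1ccc(O)c(OC)c1.[Cl-] | intermediate
5 | 4-hydroxy-2-[(E)-2-(4-hydroxy-3-methoxyphenyl)ethenyl]-6-methoxybenzaldehyde | O=Cc1c(OC)cc(O)cc1/C=C/c1ccc(O)c(OC)c1 | intermediate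
6 | 5-bromobenzene-1,3-diol (5-bromoresorcinol) | Oc1cc(O)cc(Br)c1 | starting material
7 | 5-[(E)-2-(4-hydroxy-3-methoxyphenyl)ethenyl]benzene-1,3-diol (isorhapontigenin) | COc1cc(/C=C/c2cc(O)cc(O)c2)ccc1O | intermediate
8 | 5-[2-(4-hydroxy-3-methoxyphenyl)ethyl]benzene-1,3-diol (dihydroisorhapontigenin) | COc1cc(CCc2cc(O)cc(O)c2)ccc1O | intermediate
9 | 5-[2-(4-hydroxy-3-methoxyphenyl)ethyl]cyclohexane-1,3-dione | COc1cc(CCC2CC(=O)CC(=O)C2)ccc1O | intermediate
10 | 2-{4-hydroxy-2-[(E)-2-(4-hydroxy-3-methoxyphenyl)ethenyl]-6-methoxybenzylidene}-5-[2-(4-hydroxy-3-methoxyphenyl)ethyl]cyclohexane-1,3-dione (racemic) | O=C1CC(CCc2ccc(O)c(OC)c2)CC(=O)C1=Cc1c(OC)cc(O)cc1/C=C/c1ccc(O)c(OC)c1 | intermediate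
11 | 2-{4-hydroxy-2-[(E)-2-(4-hydroxy-3-methoxyphenyl)ethenyl]-6-methoxybenzyl}-5-[2-(4-hydroxy-3-methoxyphenyl)ethyl]cyclohexane-1,3-dione (drawn as diketone, enolises freely, C2/C5 not defined) | O=C1CC(CCc2ccc(O)c(OC)c2)CC(=O)C1Cc1c(OC)cc(O)cc1/C=C/c1ccc(O)c(OC)c1 | intermediate
12 | 2-{4-hydroxy-2-[(E)-2-(4-hydroxy-3-methoxyphenyl)ethenyl]-6-methoxybenzyl}-5-[2-(4-hydroxy-3-methoxyphenyl)ethyl]-3-methoxycyclohex-2-en-1-one (racemic at C5) | COC1=C(Cc2c(OC)cc(O)cc2/C=C/c2ccc(O)c(OC)c2)C(=O)CC(CCc2ccc(O)c(OC)c2)C1 | intermediate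
13 | 2-{4-hydroxy-2-[2-(4-hydroxy-3-methoxyphenyl)ethyl]-6-methoxybenzyl}-5-[2-(4-hydroxy-3-methoxyphenyl)ethyl]-3-methoxyphenol (CNP0079000.0, achiral) | COc1cc(CCc2cc(O)c(Cc3c(CCc4ccc(O)c(OC)c4)cc(O)cc3OC)c(OC)c2)ccc1O | target

**Step count**
Total: 6 steps, with no protecting groups.
Longest linear sequence: 4 steps (1, 2, 5, 6 or 3, 4, 5, 6).

**Three steps most likely to fail**

*Step 6 (the new step).*
- Dehydrogenation of a tetrasubstituted vinylogous ester on Pd/C may be too slow at 140 °C.
- The hydrogen balance may drift, leaving stilbene or non-aromatised material.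
- Compound 11 may partly revert to a quinone methide and the dione during the acid stage.

The fallback uses known chemistry only. It sets out from 11 and comes back at 13. The hydrogen shuttle is given up, and reduction and oxidation are done separately. The stilbene is hydrogenated (H2 1 atm, 10% Pd/C, EtOH, 25 °C) to the saturated benzyl dione F1. This is converted with MeOH, TsOH·H2O and 3 Å MS at 60 °C into the isolated saturated vinylogous methyl ester F2. F2 is then aromatised by the established aerobic dehydrogenation of cyclohexenones to phenols with divalent palladium (Pd(O2CCF3)2 5 mol %, 2-(dimethylamino)pyridine 10 mol %, TsOH 20 mol %, O2 1 atm, DMSO, 80 °C) to give 13.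

*Step 2.*
- The preference for attack para to OH over para to OMe may be only moderate on this substrate.
- The hydroxystilbene may suffer from the HCl that is released.

The fallback sets out from 7 and comes back at 5, so steps 1 and 2 and compounds 2 to 4 drop out. Regiochemistry is fixed by symmetry and chelation instead of by a para preference. Vilsmeier–Haack formylation of the symmetric resorcinol ring of 7 gives the dihydroxy aldehyde F3. MOMCl/iPr2NEt (2.1 equiv, CH2Cl2, 0 °C) caps only the two non-chelated phenols to give the bis-MOM ether F4. MeI/K2CO3 in DMF methylates the remaining chelated ortho-OH to give the methylated bis-MOM ether F5. HCl in MeOH at 40 °C, followed by aqueous work-up, removes both MOM groups and returns 5.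

*Step 5.*
- The di-ortho-substituted, electron-rich aldehyde may condense slowly.
- Double addition of the dione could then compete.

The fallback sets out from 5 (partner 9) and comes back at 11. The polarity source is changed from an aldehyde plus a hydride donor to a quinone methide. NaBH4 in EtOH at 0 °C reduces 5 to the benzylic alcohol F6. On warming with 9 in aqueous EtOH at 70 °C (the dione acts as its own acid catalyst), F6 loses water to the para-quinone methide F7. The known 1,6-conjugate addition of C2 of the 1,3-dione then gives 11.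

**Further compounds**
F1 | step 6 | 2-{4-hydroxy-2-[2-(4-hydroxy-3-methoxyphenyl)ethyl]-6-methoxybenzyl}-5-[2-(4-hydroxy-3-methoxyphenyl)ethyl]cyclohexane-1,3-dione | O=C1CC(CCc2ccc(O)c(OC)c2)CC(=O)C1Cc1c(OC)cc(O)cc1CCc1ccc(O)c(OC)c1
F2 | step 6 | 2-{4-hydroxy-2-[2-(4-hydroxy-3-methoxyphenyl)ethyl]-6-methoxybenzyl}-5-[2-(4-hydroxy-3-methoxyphenyl)ethyl]-3-methoxycyclohex-2-en-1-one (racemic) | COC1=C(Cc2c(OC)cc(O)cc2CCc2ccc(O)c(OC)c2)C(=O)CC(CCc2ccc(O)c(OC)c2)C1
F3 | step 2 | 2,4-dihydroxy-6-[(E)-2-(4-hydroxy-3-methoxyphenyl)ethenyl]benzaldehyde | O=Cc1c(O)cc(O)cc1/C=C/c1ccc(O)c(OC)c1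
F4 | step 2 | 2-hydroxy-4-(methoxymethoxy)-6-{(E)-2-[3-methoxy-4-(methoxymethoxy)phenyl]ethenyl}benzaldehyde | O=Cc1c(O)cc(OCOC)cc1/C=C/c1ccc(OCOC)c(OC)c1
F5 | step 2 | 2-methoxy-4-(methoxymethoxy)-6-{(E)-2-[3-methoxy-4-(methoxymethoxy)phenyl]ethenyl}benzaldehyde | O=Cc1c(OC)cc(OCOC)cc1/C=C/c1ccc(OCOC)c(OC)c1
F6 | step 5 | 4-(hydroxymethyl)-3-[(E)-2-(4-hydroxy-3-methoxyphenyl)ethenyl]-5-methoxyphenol | OCc1c(OC)cc(O)cc1/C=C/c1ccc(O)c(OC)c1
F7 | step 5 | 3-[(E)-2-(4-hydroxy-3-methoxyphenyl)ethenyl]-5-methoxy-4-methylidenecyclohexa-2,5-dien-1-one | C=C1C(OC)=CC(=O)C=C1/C=C/c1ccc(O)c(OC)c1
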